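**Retrosynthetic overview**
- The strategy rests on the 5-alkylresorcinol ring, the only ring of the target: Ar1 carries the (S)-16-hydroxyheptadecyl chain, Ar3 and Ar5 carry OH, and Ar2, Ar4 and Ar6 carry H.
- Key disconnection: bonds Ar2–Ar3 and Ar4–Ar5 (Ar5–Ar6 is broken and re-formed). This gives a 3-alkylcyclobut-2-enone (Ar5, Ar6, Ar1, Ar2; its ketone O becomes the Ar5 hydroxyl) and ethoxyacetylene (Ar3, Ar4; its ether O becomes the Ar3 oxygen).
- The cyclobutenone is cut to a terminal alkyne and dichloroketene. The alkyne comes from hexadec-1-yne and (S)-propylene oxide, which supplies the stereocentre, by epoxide opening and alkyne zipper isomerisation.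
- Ring order: the four-membered ring first (ketene–alkyne cycloaddition), then the benzene ring by the thermal cascade. De-ethylation and pivalate removal finish the route.

Key step: step 6

Remark on the chemistry: ethoxyacetylene is taken as its commercial hexanes solution, and the transient sp3 ring carbon of the vinylcyclobutenone intermediate forms without control, which does not matter because it is lost on aromatisation.

**Step 1**
Reactants: 1 hexadec-1-yne; 2 (S)-propylene oxide
Product: 4 (S)-nonadec-4-yn-2-ol, via lithium hexadec-1-yn-1-ide 3 (not isolated)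
Conditions: n-BuLi, THF, −78 °C; BF3·OEt2; then 2, −78 °C; H2O
Reagents that add atoms: none
Why: Yamaguchi–Hirao epoxide opening, in which the lithium acetylide attacks the BF3-activated epoxide at its unsubstituted CH2 by SN2, so the C–O bond of the stereocentre is never broken and the (S) configuration of 2 is carried into 4.

**Step 2**
Reactants: 4 (S)-nonadec-4-yn-2-ol
Product: 5 (S)-nonadec-18-yn-2-ol
Conditions: KH, H2N(CH2)3NH2, rt (forms KAPA); add 4 in THF, rt; H2O, 0 °C
Reagents that add atoms: none
Why: Alkyne zipper reaction, in which potassium 3-aminopropylamide walks the triple bond along the chain by propargyl–allenyl proton shifts until it is trapped as the terminal potassium acetylide, while the carbinol C–H next to the alkoxide is not removed, so the (S) centre should survive.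

**Step 3**
Reactants: 5 (S)-nonadec-18-yn-2-ol
Product: 6 (S)-nonadec-18-yn-2-yl pivalate
Conditions: PivCl, pyridine, DMAP (cat.), CH2Cl2, 0 °C → rt
Reagents that add atoms: pivaloyl chloride, CC(C)(C)C(Cl)=O
Why: DMAP-catalysed acylation of the secondary alcohol at oxygen, with retention because the C–O bond of the stereocentre is untouched, installs a hindered ester that should tolerate the zinc reagents, the thermal step and BBr3.

**Step 4**
Reactants: 6 (S)-nonadec-18-yn-2-yl pivalate; 7 trichloroacetyl chloride
Product: 9 (S)-17-(4,4-dichloro-3-oxocyclobut-1-en-1-yl)heptadecan-2-yl pivalate, via dichloroketene 8 (not isolated)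
Conditions: 7 (slow addition), Zn–Cu couple, Et2O/DME, rt
Reagents that add atoms: none
Why: Ketene–alkyne [2+2] cycloaddition, in which dichloroketene made by zinc dechlorination of 7 bonds through its carbonyl carbon to the unsubstituted alkyne carbon, giving the 3-alkyl-4,4-dichlorocyclobutenone while the remote ester stays inert.

**Step 5**
Reactants: 9 (S)-17-(4,4-dichloro-3-oxocyclobut-1-en-1-yl)heptadecan-2-yl pivalate
Product: 10 (S)-17-(3-oxocyclobut-1-en-1-yl)heptadecan-2-yl pivalate
Conditions: Zn dust, AcOH, TMEDA, EtOH, 0 °C → rt
Reagents that add atoms: none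
Why: Reductive dechlorination of the α,α-dichloro ketone by zinc through its zinc enolate, buffered by TMEDA/AcOH so that the sensitive cyclobutenone and the pivalate survive, and any 2,4-dichloro isomer formed by chlorine migration in step 4 should converge on the same product.

**Step 6**
Reactants: 10 (S)-17-(3-oxocyclobut-1-en-1-yl)heptadecan-2-yl pivalate; 11 ethoxyacetylene
Product: 16 (S)-17-(3-ethoxy-5-hydroxyphenyl)heptadecan-2-yl pivalate, via vinylketene 12 (not isolated), via vinylcyclobutenone 13 (not isolated), via dienylketene 14 (not isolated), via cyclohexadienone 15 (not isolated)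
Conditions: 11 (3 equiv), PhMe, sealed tube, 80 °C then 110 °C
Reagents that add atoms: none
Why: Danheiser benzannulation, a known thermal cascade of cyclobutenones with alkoxyalkynes: four-electron electrocyclic opening of 10 gives vinylketene 12, whose ketene C=C adds to 11 in a [2+2] cycloaddition (forming Ar4–Ar5 and Ar2–Ar3) to give 13. A second four-electron opening gives dienylketene 14, and the benzene ring is closed by six-electron electrocyclisation (re-forming Ar5–Ar6) to dienone 15, which tautomerises to the phenol. No new stereocentre remains, since the sp3 centre of 13 is lost on ring opening, and the remote (S) carbinol centre is not involved. The selectivity needed is regiochemical: the nucleophilic unsubstituted carbon of the polarised ynol ether bonds to the electrophilic ketene carbonyl carbon, which places OEt and OH 1,3 to each other and the chain meta to both. The chain offers only a saturated backbone and a hindered ester, neither of which traps ketenes, and the excess of 11 should keep the vinylketene from acylating the phenol product.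

**Step 7**
Reactants: 16 (S)-17-(3-ethoxy-5-hydroxyphenyl)heptadecan-2-yl pivalate
Product: 17 (S)-17-(3,5-dihydroxyphenyl)heptadecan-2-yl pivalate
Conditions: BBr3 (4 equiv), CH2Cl2, −78 → 0 °C; then H2O
Reagents that add atoms: none
Why: Lewis-acid ether cleavage, in which BBr3 binds the aryl ether oxygen and bromide removes the ethyl group by SN2 to leave an aryl borate that water hydrolyses, while the hindered and less basic secondary pivalate should stay intact at low temperature so the stereocentre is not touched.

**Step 8**
Reactants: 17 (S)-17-(3,5-dihydroxyphenyl)heptadecan-2-yl pivalate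
Product: 18 Hansfordiol A, 5-[(16S)-16-hydroxyheptadecyl]benzene-1,3-diol
Conditions: LiAlH4, THF, 0 °C → rt; then 1 M HCl
Reagents that add atoms: none
Why: Hydride reduction of the ester with acyl–oxygen cleavage releases the secondary alcohol with retention, since the C–O bond at the stereocentre is never broken, and the phenols are only deprotonated and return on acidic work-up.

**Compound list**
1 | hexadec-1-yne | CCCCCCCCCCCCCCC#C | starting material
2 | (S)-propylene oxide | C[C@H]1CO1 | starting material
3 | lithium hexadec-1-yn-1-ide | [Li+].[C-]#CCCCCCCCCCCCCCC | intermediate (not isolated)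
4 | (S)-nonadec-4-yn-2-ol | C[C@H](O)CC#CCCCCCCCCCCCCCC | intermediate
5 | (S)-nonadec-18-yn-2-ol | C[C@H](O)CCCCCCCCCCCCCCCC#C | intermediate
6 | (S)-nonadec-18-yn-2-yl pivalate | C[C@H](OC(=O)C(C)(C)C)CCCCCCCCCCCCCCCC#C | intermediate
7 | trichloroacetyl chloride | ClC(Cl)(Cl)C(Cl)=O | starting material
8 | dichloroketene | ClC(Cl)=C=O | intermediate (not isolated)
9 | (S)-17-(4,4-dichloro-3-oxocyclobut-1-en-1-yl)heptadecan-2-yl pivalate | C[C@H](OC(=O)C(C)(C)C)CCCCCCCCCCCCCCCC1=CC(=O)C1(Cl)Cl | intermediate
10 | (S)-17-(3-oxocyclobut-1-en-1-yl)heptadecan-2-yl pivalate | C[C@H](OC(=O)C(C)(C)C)CCCCCCCCCCCCCCCC1=CC(=O)C1 | intermediate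
11 | ethoxyacetylene | CCOC#C | starting material
12 | vinylketene, (S)-18-methylidene-20-oxoicos-19-en-2-yl pivalate | C[C@H](OC(=O)C(C)(C)C)CCCCCCCCCCCCCCCC(=C)C=C=O | intermediate (not isolated)
13 | vinylcyclobutenone, (2S)-17-(2-ethoxy-4-oxocyclobut-2-en-1-yl)octadec-17-en-2-yl pivalate, ring sp3 carbon unassigned | C[C@H](OC(=O)C(C)(C)C)CCCCCCCCCCCCCCCC(=C)C1C(OCC)=CC1=O | intermediate (not isolated)
14 | dienylketene, (2S,19E)-20-ethoxy-18-methylidene-22-oxodocosa-19,21-dien-2-yl pivalate, ketene and alkenyl terminus cis on the central double bond | CCOC(/C=C=O)=C/C(=C)CCCCCCCCCCCCCCC[C@H](C)OC(=O)C(C)(C)C | intermediate (not isolated)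
15 | cyclohexadienone, (S)-17-(3-ethoxy-5-oxocyclohexa-1,3-dien-1-yl)heptadecan-2-yl pivalate | C[C@H](OC(=O)C(C)(C)C)CCCCCCCCCCCCCCCC1=CC(OCC)=CC(=O)C1 | intermediate (not isolated)
16 | (S)-17-(3-ethoxy-5-hydroxyphenyl)heptadecan-2-yl pivalate | C[C@H](OC(=O)C(C)(C)C)CCCCCCCCCCCCCCCc1cc(O)cc(OCC)c1 | intermediate
17 | (S)-17-(3,5-dihydroxyphenyl)heptadecan-2-yl pivalate | C[C@H](OC(=O)C(C)(C)C)CCCCCCCCCCCCCCCc1cc(O)cc(O)c1 | intermediate
18 | Hansfordiol A, 5-[(16S)-16-hydroxyheptadecyl]benzene-1,3-diol | C[C@H](O)CCCCCCCCCCCCCCCc1cc(O)cc(O)c1 | target

**Totals**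
Total step count: 8. Longest linear sequence: 8 steps (1 and 2 to 18).

**Steps most likely to fail**

Step 6 (benzannulation). The ynol ether may be lost by evaporation or by fragmentation to ketene and ethene before the cyclobutenone opens, the vinylketene may dimerise, or the phenol product may be acylated by a second vinylketene. An aryl ester formed in that way should be returned to 16 by K2CO3 in MeOH, which the secondary pivalate tolerates. If the cascade itself fails, the fallback buys the resorcinol ring instead of building it; it sets out from 2 and comes back at 18. Lithiated tetradec-1-yne (n-BuLi, BF3·OEt2, THF, −78 °C) opens 2 to (S)-heptadec-4-yn-2-ol F1. The same zipper isomerisation as in step 2 gives (S)-heptadec-16-yn-2-ol F2. Sonogashira coupling of F2 with 1,3-bis(benzyloxy)-5-bromobenzene (PdCl2(PPh3)2, CuI, Et3N, 70 °C) gives (S)-17-[3,5-bis(benzyloxy)phenyl]heptadec-16-yn-2-ol F3. Hydrogenation over Pd/C in EtOAc/EtOH should saturate the triple bond and remove both benzyl ethers, giving 18 directly.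

Step 7 (de-ethylation). BBr3 may also attack the secondary pivalate, by acyl cleavage or by ionisation of the secondary C–O bond with bromide formation and erosion of configuration, or the de-ethylation may stay incomplete at the temperature the ester tolerates. The fallback sets out from 16 and comes back at 18; it reverses the order so that no ester meets the Lewis acid and switches to a hard acid and soft nucleophile pair. LiAlH4 in THF at 0 °C removes the pivalate to give (S)-3-ethoxy-5-(16-hydroxyheptadecyl)phenol F4. AlCl3 and EtSH in CH2Cl2 (0 °C → rt) should then remove the ethyl group by SN2 attack of the thiol on the aluminium-bound ether, conditions under which an unactivated secondary aluminium alkoxide is not substituted. A thiolate in DMF is not proposed, because the phenoxide of a resorcinol monoether resists nucleophilic dealkylation.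

Step 4 (dichloroketene cycloaddition). Oligomerisation of dichloroketene may outpace its addition to the unactivated alkyne, and ZnCl2 may promote chlorine migration and decomposition of the adduct. The fallback sets out from 6 and comes back at 10, bypassing 9 and step 5, by a keteniminium [2+2] cycloaddition. N,N-dimethylacetamide, Tf2O and 2,4,6-collidine in ClCH2CH2Cl at reflux generate the keteniminium triflate, which adds to the alkyne of 6 with the same regiochemistry. The adduct is N,N-dimethyl-3-[(S)-16-(pivaloyloxy)heptadecyl]cyclobut-2-en-1-iminium triflate F5, which water should hydrolyse to 10.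

**Further compounds**
F1 | step 6 | (S)-heptadec-4-yn-2-ol | C[C@H](O)CC#CCCCCCCCCCCCC
F2 | step 6 | (S)-heptadec-16-yn-2-ol | C[C@H](O)CCCCCCCCCCCCCC#C
F3 | step 6 | (S)-17-[3,5-bis(benzyloxy)phenyl]heptadec-16-yn-2-ol | C[C@H](O)CCCCCCCCCCCCCC#Cc1cc(OCc2ccccc2)cc(OCc2ccccc2)c1
F4 | step 7 | (S)-3-ethoxy-5-(16-hydroxyheptadecyl)phenol | C[C@H](O)CCCCCCCCCCCCCCCc1cc(O)cc(OCC)c1
F5 | step 4 | N,N-dimethyl-3-[(S)-16-(pivaloyloxy)heptadecyl]cyclobut-2-en-1-iminium triflate | C[C@H](OC(=O)C(C)(C)C)CCCCCCCCCCCCCCCC1=CC(=[N+](C)C)C1.[O-]S(=O)(=O)C(F)(F)F
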